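**Retrosynthetic overview**
1. 16 ⇐ 15 (C8 alcohol to ketone) ⇐ 14 (vinyl to isobutenyl by cross-metathesis).
2. Ring D ⇐ quinone tetraol 13 by a new acid-catalysed dehydrative oxa-SN2′ cyclisation (C9–O adds to C2′, C1–OH leaves, C1′=C1 forms, C2′ is set).
3. Rings B and C together ⇐ vinyl quinone 9 by an intramolecular vinyl quinone Diels–Alder reaction with water capture at C1 (C2, C6, C7 set from C3).
4. 9 ⇐ enal 5 + chiral γ-silylallylborane (sets C9) ⇐ Heck coupling of 2-iodo-1,4-dimethoxybenzene with (E)-8-hydroxylinalool ⇐ (S)-linalool (C3).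
5. Ring order: A (bought as the arene) → B and C in one step → D.

Assumption: (S)-(+)-linalool is bought in ≥98% ee.
Labels used below: terpenoid chain C1–C11 counted from ring A (C1 = ring B CH next to ring A; C2 and C6 = ring B/C fusion carbons; C3 = C(CH3)OH; C7 = quaternary C–CH3; C8 = ring D carbonyl carbon; C9 = ring D O–CH; C10=C11 = side-chain alkene). Ring A: C1′ (bonded to C1), C2′ (bonded to C7 and the ring D oxygen), C3′ and C6′ carbonyls. In these labels the target is (2R,3S,6S,7R,9R,2′S).

**Step 1**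
Reactants: 1 (S)-(+)-linalool
Product: 2 (2E,6S)-2,6-dimethylocta-2,7-diene-1,6-diol
Conditions: SeO2 (0.1 equiv), t-BuOOH (70% aq, 2 equiv), salicylic acid (0.1 equiv), CH2Cl2, rt
Reagents that add atoms: tert-butyl hydroperoxide, CC(C)(C)OO
Why: Selenium dioxide allylic oxidation (ene then [2,3]-sigmatropic shift, catalytic in selenium) hydroxylates the (E)-methyl of the trisubstituted alkene selectively and leaves the carbinol stereocentre untouched.

**Step 2**
Reactants: 2 (2E,6S)-2,6-dimethylocta-2,7-diene-1,6-diol; 3 2-iodo-1,4-dimethoxybenzene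
Product: 4 (2E,6S,7E)-8-(2,5-dimethoxyphenyl)-2,6-dimethylocta-2,7-diene-1,6-diol
Conditions: Pd(OAc)2 (5 mol%), Bu4NCl, NaHCO3, DMF, 60 °C
Reagents that add atoms: none
Why: Heck reaction under Jeffery conditions; the aryl-palladium species adds to the unhindered vinyl terminus and, with a quaternary carbinol carbon next to it, β-hydride elimination can only give the (E)-styrene.

**Step 3**
Reactants: 4 (2E,6S,7E)-8-(2,5-dimethoxyphenyl)-2,6-dimethylocta-2,7-diene-1,6-diol
Product: 5 (2E,6S,7E)-8-(2,5-dimethoxyphenyl)-6-hydroxy-2,6-dimethylocta-2,7-dienal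
Conditions: MnO2 (15 equiv), CH2Cl2, rt
Reagents that add atoms: none
Why: MnO2 oxidises only the primary allylic alcohol to the (E)-enal; the tertiary alcohol cannot be oxidised.

**Step 4**
Reactants: 5 (2E,6S,7E)-8-(2,5-dimethoxyphenyl)-6-hydroxy-2,6-dimethylocta-2,7-dienal
Product: 7 (3R,4S,5E,9S,10E)-11-(2,5-dimethoxyphenyl)-5,9-dimethylundeca-1,5,10-triene-3,4,9-triol, via borinate adduct 6 (not isolated)
Conditions: allyl(diisopropylamino)dimethylsilane, n-BuLi, TMEDA, Et2O, 0 °C; (+)-Ipc2BOMe [(+)-B-methoxydiisopinocampheylborane, from (−)-α-pinene], −78 °C; BF3·OEt2 (1.0 equiv); 5 (0.5 equiv), −78 °C; then H2O2, KF, KHCO3, THF/MeOH, rt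
Reagents that add atoms: allyl(diisopropylamino)dimethylsilane, C=CC[Si](C)(C)N(C(C)C)C(C)C; hydrogen peroxide, OO
Why: Reagent-controlled allylboration through a chair (Zimmerman–Traxler) transition state: the (E)-γ-silylallyl-B(Ipc)2 reagent attacks the Re face of the enal to give the anti β-hydroxy allylsilane, and Tamao–Fleming oxidation replaces silicon by OH with retention, so C9 (the vinyl-bearing carbinol) is R and C8 is S (C8 is erased in step 11).

**Step 5**
Reactants: 7 (3R,4S,5E,9S,10E)-11-(2,5-dimethoxyphenyl)-5,9-dimethylundeca-1,5,10-triene-3,4,9-triol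
Product: 8 (1E,3S,6E)-1-(2,5-dimethoxyphenyl)-7-[(4S,5R)-2,2-dimethyl-5-vinyl-1,3-dioxolan-4-yl]-3-methylocta-1,6-dien-3-ol
Conditions: Me2C(OMe)2, PPTS (5 mol%), CH2Cl2, 0 °C
Reagents that add atoms: 2,2-dimethoxypropane, COC(C)(C)OC
Why: Acid-catalysed transketalisation closes the 1,2-diol to the cis-dioxolane far faster than the tertiary alcohol reacts; this masks the glycol against cerium-mediated cleavage and keeps the dienophile side compact.

**Step 6**
Reactants: 8 (1E,3S,6E)-1-(2,5-dimethoxyphenyl)-7-[(4S,5R)-2,2-dimethyl-5-vinyl-1,3-dioxolan-4-yl]-3-methylocta-1,6-dien-3-ol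
Product: 9 2-{(1E,3S,6E)-7-[(4S,5R)-2,2-dimethyl-5-vinyl-1,3-dioxolan-4-yl]-3-hydroxy-3-methylocta-1,6-dien-1-yl}cyclohexa-2,5-diene-1,4-dione (used at once)
Conditions: (NH4)2Ce(NO3)6 (2.5 equiv), MeCN/H2O (3:1), 0 °C, 10 min
Reagents that add atoms: water, O
Why: Oxidative demethylation of a p-dimethoxyarene through its radical cation; water supplies both quinone oxygens, and the short cold reaction spares the acetonide and the alkenes.

**Step 7**
Reactants: 9 vinyl quinone
Product: 12 hydroxyalkyl quinone acetonide (C1 epimers), via isoquinone methide 10 (not isolated), via hydroquinone 11 (not isolated)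
Conditions: PhMe/H2O (1:1), degassed, 60 °C; then Ag2O, rt
Reagents that add atoms: water, O
Why: Intramolecular vinyl quinone Diels–Alder reaction (inverse electron demand; (E)-vinyl quinone as diene, tethered (E)-trisubstituted alkene as dienophile) forms C2–C6 and C2′–C7 through the trans-fused transition state with the C3 hydroxyl inside and the C3 methyl anti to the dienophile, as in known linalool-derived vinyl quinone cycloadditions. This sets C2, C6 and C7 (7-CH3 cis to C5, C3–OH cis to C1). Water then adds 1,4 to the isoquinone methide at C1, the adduct aromatises, and Ag2O returns the quinone.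

**Step 8**
Reactants: 12 hydroxyalkyl quinone acetonide (C1 epimers)
Product: 13 quinone tetraol (C1 epimers)
Conditions: PPTS (0.2 equiv), MeOH, 40 °C
Reagents that add atoms: none
Why: Acid-catalysed acetal exchange (methanolysis) opens the strained cis-dioxolane; the weak acid neither ionises the quinone carbinol nor dehydrates the tertiary alcohol.

**Step 9**
Reactants: 13 quinone tetraol (C1 epimers)
Product: 14 tetracyclic vinyl furanol
Conditions: (PhO)2P(O)OH (20 mol%), 4 Å MS, CH2Cl2, 40 °C
Reagents that add atoms: none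
Why: Proposed new method: Brønsted-acid-catalysed dehydrative dearomatising oxa-cyclisation, a formal intramolecular SN2′ etherification of a (1-hydroxyalkyl)quinone. The phosphoric acid activates the C6′ carbonyl so that the C9 hydroxyl adds 5-exo to the fully substituted quinone carbon C2′; it can only reach the face that carries C8, so ring D is cis-fused and C2′ is set as in the target. The resulting C6′ enol then expels the C1 hydroxyl as water to give the C1′=C1 enone, which makes the otherwise reversible oxa-Michael step irreversible (sieves remove the water) and lets both C1 epimers converge. The closest known reaction types are acid-catalysed intramolecular oxa-Michael additions to quinones, the dehydration of β-hydroxy ketones, and (in reverse) the hydration of isoquinone methides at this carbon.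

**Step 10**
Reactants: 14 tetracyclic vinyl furanol
Product: 15 (8S)-C8 carbinol of the target
Conditions: second-generation Grubbs catalyst (5 mol%), 2-methyl-2-butene/CH2Cl2 (1:1), 40 °C
Reagents that add atoms: 2-methyl-2-butene, CC=C(C)C
Why: Olefin cross-metathesis with a large excess of 2-methyl-2-butene converts the terminal vinyl into the isobutenyl group; the enedione and dienone alkenes are electron-poor and inert to the ruthenium carbene, and no stereocentre is touched.

**Step 11**
Reactants: 15 (8S)-C8 carbinol of the target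
Product: 16 CNP0156201.1 (target)
Conditions: DMP, pyridine, CH2Cl2, 0 °C → rt
Reagents that add atoms: none
Why: Dess–Martin oxidation of the only secondary alcohol (the tertiary one is inert) under non-basic conditions, so the now enolisable C9 stereocentre is formed last and is not epimerised.

**Compound list**
1 | (S)-(+)-linalool, (3S)-3,7-dimethylocta-1,6-dien-3-ol | C=C[C@@](C)(O)CCC=C(C)C | starting material
2 | (2E,6S)-2,6-dimethylocta-2,7-diene-1,6-diol ((E)-8-hydroxylinalool) | C=C[C@@](C)(O)CC/C=C(\C)CO | intermediate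
3 | 2-iodo-1,4-dimethoxybenzene | COc1ccc(OC)c(I)c1 | starting material
4 | (2E,6S,7E)-8-(2,5-dimethoxyphenyl)-2,6-dimethylocta-2,7-diene-1,6-diol | COc1ccc(OC)c(/C=C/[C@@](C)(O)CC/C=C(\C)CO)c1 | intermediate
5 | (2E,6S,7E)-8-(2,5-dimethoxyphenyl)-6-hydroxy-2,6-dimethylocta-2,7-dienal | COc1ccc(OC)c(/C=C/[C@@](C)(O)CC/C=C(\C)C=O)c1 | intermediate
6 | borinate adduct: 7 with the C4 oxygen (label C8) as O–B(Ipc)2 and the C3 hydroxyl (label C9) replaced by SiMe2N(i-Pr)2, same configurations (3R,4S) | COc1ccc(OC)c(/C=C/[C@@](C)(O)CC/C=C(\C)[C@H](OB([C@H]2C[C@H]3C[C@@H]([C@@H]2C)C3(C)C)[C@H]2C[C@H]3C[C@@H]([C@@H]2C)C3(C)C)[C@H]([Si](C)(C)N(C(C)C)C(C)C)C=C)c1 | intermediate (not isolated)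
7 | (3R,4S,5E,9S,10E)-11-(2,5-dimethoxyphenyl)-5,9-dimethylundeca-1,5,10-triene-3,4,9-triol (anti-3,4-diol; label C9 R, C8 S, C3 S) | COc1ccc(OC)c(/C=C/[C@@](C)(O)CC/C=C(\C)[C@H](O)[C@H](O)C=C)c1 | intermediate
8 | (1E,3S,6E)-1-(2,5-dimethoxyphenyl)-7-[(4S,5R)-2,2-dimethyl-5-vinyl-1,3-dioxolan-4-yl]-3-methylocta-1,6-dien-3-ol (cis-dioxolane) | COc1ccc(OC)c(/C=C/[C@@](C)(O)CC/C=C(\C)[C@@H]2OC(C)(C)O[C@@H]2C=C)c1 | intermediate
9 | vinyl quinone: 2-{(1E,3S,6E)-7-[(4S,5R)-2,2-dimethyl-5-vinyl-1,3-dioxolan-4-yl]-3-hydroxy-3-methylocta-1,6-dien-1-yl}cyclohexa-2,5-diene-1,4-dione | O=C1C=CC(=O)C(/C=C/[C@@](C)(O)CC/C=C(\C)[C@@H]2OC(C)(C)O[C@@H]2C=C)=C1 | intermediate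
10 | isoquinone methide cycloadduct: ring A cyclohex-2-ene-1,4-dione with exocyclic C1′=C1 and H on C2′ (cis to 7-CH3); rings B/C trans-fused; C7 bears CH3 and the dioxolanyl group; C2, C3, C6, C7 as in 16 | O=C1C=CC(=O)C2=C[C@@H]3[C@H](CC[C@]3(C)O)[C@@](C)([C@@H]3OC(C)(C)O[C@@H]3C=C)[C@@H]12 | intermediate (not isolated)
11 | hydroquinone: 12 with ring A as the 3′,6′-dihydroxybenzene (C1–OH, both epimers) | Oc1ccc(O)c2c1[C@](C)([C@@H]1OC(C)(C)O[C@@H]1C=C)[C@H]1CC[C@](C)(O)[C@@H]1C2O | intermediate (not isolated)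
12 | hydroxyalkyl quinone acetonide: ring A 1,4-benzoquinone fused at C1′/C2′ to ring B; C1–OH (both epimers); C7 bears CH3 and the cis-(4S,5R)-2,2-dimethyl-5-vinyl-1,3-dioxolan-4-yl group (C8 S, C9 R); ring C trans-fused cyclopentanol with C3–OH cis to C1; C2, C3, C6, C7 as in 16 | O=C1C=CC(=O)C2=C1[C@](C)([C@@H]1OC(C)(C)O[C@@H]1C=C)[C@H]1CC[C@](C)(O)[C@@H]1C2O | intermediate
13 | quinone tetraol: 12 with the free (8S,9R)-8,9-diol (C1–OH both epimers) | O=C1C=CC(=O)C2=C1[C@](C)([C@H](O)[C@H](O)C=C)[C@H]1CC[C@](C)(O)[C@@H]1C2O | intermediate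
14 | tetracyclic vinyl furanol: 16 with a vinyl group on C9 in place of isobutenyl and (8S)-CH(OH) in place of the C8 ketone; ring D cis-fused, all other centres as in 16 | C=C[C@H]1O[C@@]23C(=O)C=CC(=O)C2=C[C@@H]2[C@H](CC[C@]2(C)O)[C@@]3(C)[C@@H]1O | intermediate
15 | (8S)-C8 carbinol of the target (16 with C8 as CH(OH)) | CC(C)=C[C@H]1O[C@@]23C(=O)C=CC(=O)C2=C[C@@H]2[C@H](CC[C@]2(C)O)[C@@]3(C)[C@@H]1O | intermediate
16 | CNP0156201.1, (2R,3S,6S,7R,9R,2′S) in the labels above | CC(C)=C[C@H]1O[C@@]23C(=O)C=CC(=O)C2=C[C@@H]2[C@H](CC[C@]2(C)O)[C@@]3(C)C1=O | target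

**Step count and risks**
Total steps: 11. Longest linear sequence: 11 (from 1).

Most likely to fail:

Step 9 (the proposed new step): the oxa-Michael addition to a fully substituted quinone carbon may be slow, and the (1-hydroxyalkyl)quinone could instead isomerise to the acyl hydroquinone. The fallback uses known chemistry; it sets out from 12 and comes back at 14. Dess–Martin oxidation of the C1 carbinol of 12 gives the acyl quinone acetonide F1. Aqueous acetic acid (AcOH/H2O/THF, 40 °C) removes the acetonide to the acyl quinone triol F2, which is not isolated: its C9 hydroxyl adds to C2′, now the β-carbon of a doubly activated 2-acyl quinone (a well-established, strongly favoured oxa-Michael addition), to give the cyclised enolised β-diketone F3. PhNTf2/Et3N converts the acidic C1 enol into the enol triflate F4, and Pd(OAc)2/PPh3, HCO2H, Et3N in DMF reduces the triflate to C–H, which gives 14.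

Step 7: water capture of isoquinone methide 10 at C1 competes with simple tautomerisation to the C1-unoxidised hydroquinone, and the facial selectivity rests on the C3 carbinol. The fallback installs the C1 oxygen by benzylic oxidation; it sets out from 9 and comes back at 12. Heating 9 in dry toluene (60 °C) followed by a reductive work-up (aqueous Na2S2O4) gives the hydroquinone F5. MeI/K2CO3 in acetone gives the dimethyl ether F6. DDQ in wet CH2Cl2 hydroxylates the only benzylic CH2 (C1; C7 is quaternary) to the benzylic alcohol F7, and (NH4)2Ce(NO3)6 in MeCN/H2O then gives 12.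

Step 4: the borane reagent is sensitive, the free tertiary alcohol consumes some of it, and any excess BF3·OEt2 could ionise the styrenyl carbinol. The fallback is a catalytic coupling from the alcohol oxidation level; it sets out from 4 and comes back at 7. Iridium-catalysed transfer-hydrogenative anti-(benzoyloxy)allylation of allylic alcohol 4 with prop-2-ene-1,1-diyl dibenzoate ([Ir(cod)Cl]2, the SEGPHOS enantiomer that gives the (9R) product, 4-cyano-3-nitrobenzoic acid, K3PO4, THF, 90 °C) gives the anti C9 monobenzoate F8. K2CO3/MeOH removes the benzoate and gives 7.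

**Further compounds**
F1 | step 9 | acyl quinone acetonide (12 with C1 as ketone) | O=C1C=CC(=O)C2=C1[C@](C)([C@@H]1OC(C)(C)O[C@@H]1C=C)[C@H]1CC[C@](C)(O)[C@@H]1C2=O
F2 | step 9 | acyl quinone triol (F1 with the free 8,9-diol; not isolated) | O=C1C=CC(=O)C2=C1[C@](C)([C@H](O)[C@H](O)C=C)[C@H]1CC[C@](C)(O)[C@@H]1C2=O
F3 | step 9 | cyclised enolised β-diketone (14 bearing OH on C1) | C=C[C@H]1O[C@@]23C(=O)C=CC(=O)C2=C(O)[C@@H]2[C@H](CC[C@]2(C)O)[C@@]3(C)[C@@H]1O
F4 | step 9 | enol triflate (14 bearing OSO2CF3 on C1) | C=C[C@H]1O[C@@]23C(=O)C=CC(=O)C2=C(OS(=O)(=O)C(F)(F)F)[C@@H]2[C@H](CC[C@]2(C)O)[C@@]3(C)[C@@H]1O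
F5 | step 7 | hydroquinone with C1 as CH2 (acetonide) | Oc1ccc(O)c2c1[C@](C)([C@@H]1OC(C)(C)O[C@@H]1C=C)[C@H]1CC[C@](C)(O)[C@@H]1C2
F6 | step 7 | dimethyl ether of F5 | COc1ccc(OC)c2c1[C@](C)([C@@H]1OC(C)(C)O[C@@H]1C=C)[C@H]1CC[C@](C)(O)[C@@H]1C2
F7 | step 7 | benzylic alcohol (F6 with C1–OH, both epimers) | COc1ccc(OC)c2c1[C@](C)([C@@H]1OC(C)(C)O[C@@H]1C=C)[C@H]1CC[C@](C)(O)[C@@H]1C2O
F8 | step 4 | anti C9 monobenzoate of 7 | COc1ccc(OC)c(/C=C/[C@@](C)(O)CC/C=C(\C)[C@H](O)[C@H](OC(=O)c2ccccc2)C=C)c1
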